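At 40 min I read the flask, and I want the books of its substrate, the limiting reagent, closed at that moment.

| setting | west | south | flask |
|---|---|---|---|
| substrate | 20 mM | 10 mM | 20 mM |
| gas phase | 0.66 mM (held) | 0.66 mM (held) | 0.66 mM (held) |
| remark | the very flask that is asked about, followed so far | run made earlier |  |
| time |  |  | 40 min |

| run | time / min | target / % |
|---|---|---|
| west | 1.00 | 2.8 |
| west | 1.33 | 3.5 |
| west | 2.00 | 5.0 |
| west | 3.00 | 7.7 |
| west | 5.00 | 13.5 |
| west | 8.00 | 19.4 |
| west | 12.0 | 26.2 |
| south | 2.50 | 6.7 |
| south | 3.00 | 8.1 |
| south | 5.00 | 13.6 |
| south | 8.00 | 19.7 |
| south | 12.0 | 26.2 |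
| south | 20.0 | 36.1 |
| south | 30.0 | 42.9 |

(scatter of a reading: 0.3 percentage points)

- the numbers in the tables scatter by 0.3 percentage points (one standard deviation)
- at the start none of the gas phase is in solution

* how much target there is at 40 min, in percent of the substrate charged
* the change that raises the amount of target at 40 min, in percent of the substrate charged most ("none" if none brings more than 2 percentage points) (ash / cedar / none)
* amount of target at 40 min, in percent of the substrate charged, after ash

- ash: doubling the saturation concentration of gas phase, all else as stated
- cedar: doubling the transfer coefficient of the gas phase, all else as stated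

The west and south runs both stand at 26.2% and 26.2% after 12.0 min, so I read the south run as the later part of the west curve. In the south run target gains 13 percentage points from 5.00 min to 12.0 min, but 6.8 points from 20.0 min to 30.0 min. The log of the ratio of these two mean slopes, taken over the time between their midpoints, gives

λ = 0.0590 min⁻¹

This fade constant, the pseudo-first-order constant at which the rate of making target dies away, is a reading and carries the scatter. If c(dissolved gas) stays steady, c(substrate) fades at the same constant, and the books at the asked time read:

substrate left: exp(−λt) = 9.44%

target: 42.9% plus a fading last slice of 3.8 points = 46.7%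

elsewhere, by difference: 43.9%

So target takes 51.5% of the substrate consumed. The percent of target at 12.0 min does not drop when the charge is doubled, so I do not expect faster transfer to help, and I bet on ash, not cedar. If ash doubles target's part of the fade, λ becomes 0.0894 min⁻¹, target's part becomes 68.0%, and target reaches 66.1%.

The forecast gives 45%, ash and 52% after ash, noting that “The runs never varied the gas, so ash is an assumption”. My ash figure is higher than that.

The flask gives 46.2%, and 62.3% after ash, against my 66.1%; ash gains 16 points, cedar 0.53 points.

    gas phase ⇌ dissolved gas, rate k1*(csat - [dissolved gas]) (kL = 0.226 s⁻¹)
    substrate + dissolved gas → target (k = 0.816 M⁻¹ s⁻¹)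
    substrate → side product (k = 4.62 × 10⁻⁴ s⁻¹)
    dissolved gas + target → over-reaction product (k = 0.0330 M⁻¹ s⁻¹)

At the asked time the flask holds 9.41% of the substrate charged, where λ, read from the target readings, gave 9.44%. For the neighbouring flask read at 25 min, λ gives 22.9% of the substrate left, and that flask holds 23.0%.

(The data were computed for substances that don't exist.)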